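Count every amount as a fraction of the substrates charged, and hold the flask against the north run, which has the same charge with more free catalyst.

all flasks: solid reagent 22.8 mM
- north: left-handed substrate 19 mM; right-handed substrate 19 mM; free catalyst 95 µM; run made earlier
- south-west: left-handed substrate 19 mM; right-handed substrate 19 mM; free catalyst 150 µM; run made earlier
- north-west: left-handed substrate 9.5 mM; right-handed substrate 9.5 mM; free catalyst 68 µM; run made earlier
- flask: left-handed substrate 19 mM; right-handed substrate 19 mM; free catalyst 68 µM

| run | time / h | left-handed product / % | left-handed substrate / % |
|---|---|---|---|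
| north | 0.200 | 0 | 49.7 |
| north | 0.333 | 0.1 | 49.6 |
| north | 0.500 | 0.2 | 49.5 |
| north | 0.833 | 0.5 | 49.5 |
| north | 1.33 | 0.9 | 48.6 |
| north | 2.50 | 2.7 | 47.6 |
| south-west | 0.417 | 0.1 | 49.5 |
| south-west | 0.833 | 1.1 | 48.5 |
| south-west | 1.33 | 1.0 | 48.1 |
| south-west | 1.50 | 1.8 | 48.4 |
| south-west | 2.00 | 2.4 | 46.9 |
| south-west | 2.50 | 3.5 | 46.2 |
| north-west | 0.200 | 0.1 | 49.8 |
| north-west | 0.333 | 0.3 | 49.9 |
| north-west | 0.667 | 0.3 | 49.2 |
| north-west | 1.33 | 1.7 | 48.2 |
| north-west | 2.50 | 3.4 | 46.3 |

(each reading ± 0.3 percentage points)
- free catalyst is single-handed; left-handed substrate and right-handed substrate are mirror images of each other, charged as a racemate, each of them at the stated concentration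
- given per volume of solution although it is solid: solid reagent
- at the start none of the solid reagent is in solution
- apparent order in free catalyst when 10% of the left-handed substrate and right-handed substrate together are converted (percent change of the rate of making left-handed product for one percent more free catalyst charged)
- factor on the rate of making left-handed product when 10% of the left-handed substrate and right-handed substrate together are converted if free catalyst is charged twice over

Solve the two ends, then join them. With little catalyst, product follows the catalyst and the order is one; with plenty, product follows the dissolving of solid reagent and the order is zero. Join them as two hold-ups in series and call the demand ratio the catalyst's pull over the dissolving: the order is one over one plus that ratio, and doubling multiplies the rate by two over two minus the order.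

Read it from south-west against north. Catalyst rises 1.58-fold and the last product reading 1.30-fold, so the order is 0.568, a rough reading with scatter of 0.3 percentage points, and the ratio at their middle catalyst is 0.760. I scale it with catalyst and, as my own assumption, make no correction for the left-handed substrate used up at the asked conversion: 0.433 for the flask, so order 0.698 and factor 1.54. North stands at 0.605, against 0.433 for the flask, so expect the flask to run at 0.802 of north's rate, not the 0.716 of its catalyst.

The forecast gives a lower order than mine: 0.6, from 0.35 to 0.85, and factor 1.42, from 1.22 to 1.8: “Similar partial orders in catalyst and substrate point to dissolution competing with reaction.”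

The flask gives order 0.72 and factor 1.55.

    partner + catalyst intermediate A → free catalyst + left-handed product (k = 73.0 M⁻¹ min⁻¹)
    free catalyst + right-handed substrate ⇌ catalyst intermediate B (K = 19.0 M⁻¹, k = 13000 M⁻¹ min⁻¹)
    partner + free catalyst → spent catalyst (k = 0.770 M⁻¹ min⁻¹)
    partner + catalyst intermediate B → free catalyst + right-handed product (k = 7.10 M⁻¹ min⁻¹)
    free catalyst + left-handed substrate ⇌ catalyst intermediate A (K = 1000 M⁻¹, k = 5100 M⁻¹ min⁻¹)
    solid reagent ⇌ partner, rate k6*(cs6 - [partner]) while solid is left; crystals form when [partner] > cs6 (solubility = 2.70 mM, k = 0.0100 min⁻¹)

At 1.11 h partner has a half-life of 2.5 h by its step with catalyst intermediate A, the resting state, so it is lost at 0.277 h⁻¹, slower than the dissolving constant 0.600 h⁻¹, a ratio of 0.462 against the carried 0.433. Scaled to north's catalyst that ratio is 0.645 against 0.605, and the flask holds 2.60% left-handed product at 3.00 h, against north's reading of 2.7% at 2.50 h.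

The numbers in the tables are calculated for substances that don't exist, and the scatter is random.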